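**Retrosynthetic overview**
1. Target 11 ⇒ lactone C2–O1 bond (key bond, C–O) plus C3=C4: the aryloxide of 7 captures an N-formylketenimine made in the flask from aldehyde 6 and TosMIC, which supplies C2.
2. 6 ⇒ 5 (O-methylation) ⇒ 4 (hydrogenation of the pyran C=C).
3. 4 ⇒ 1 + 2: the pyran O–C bond is closed by oxa-6π ring closure of dienone 3; the hydrogen-bonded 2-OH/CHO pair steers the annulation to C3.
4. Ring order: pyran ring of the chroman unit first (step 1), lactone ring of the coumarin last (step 4); both rings are closed at oxygen.

Assumption: the target has no stereocentre or stereogenic double bond, so it is made as drawn; 7 and TosMIC are taken as catalogue chemicals.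

**Route**

Step 1
Reactants: 1 2,4-dihydroxybenzaldehyde; 2 3-methylbut-2-enal
Product: 4 5-hydroxy-2,2-dimethyl-2H-chromene-6-carbaldehyde, via dienone 3 (not isolated)
Conditions: 2 (1.5 equiv), Ca(OH)2 (1 equiv), MeOH, rt, 24–48 h
Reagents that add atoms: none
Why: Known regioselective chromenylation: the 4-phenoxide attacks the enal through C3 (aldol-type, the chelated 2-OH/CHO pair fixes the C3=C4 enol), dehydration gives dienone 3, and oxa-6π electrocyclisation forms the pyran O–C bond.

Step 2
Reactants: 4 5-hydroxy-2,2-dimethyl-2H-chromene-6-carbaldehyde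
Product: 5 5-hydroxy-2,2-dimethyl-3,4-dihydro-2H-chromene-6-carbaldehyde
Conditions: H2 (1 atm), 10% Pd/C, EtOAc, rt, 3 h
Reagents that add atoms: none
Why: Heterogeneous catalytic hydrogenation of the cis-disubstituted styrene-type alkene; the hydrogen-bonded ortho-hydroxy aldehyde and the aryl ether are inert at 1 atm.

Step 3
Reactants: 5 5-hydroxy-2,2-dimethyl-3,4-dihydro-2H-chromene-6-carbaldehyde
Product: 6 5-methoxy-2,2-dimethyl-3,4-dihydro-2H-chromene-6-carbaldehyde
Conditions: MeI (3 equiv), K2CO3 (2 equiv), DMF, 45 °C, 6 h
Reagents that add atoms: iodomethane (MeI) CI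
Why: Williamson O-methylation of the only phenol; K2CO3 in DMF breaks the intramolecular hydrogen bond and there is no other nucleophilic site.

Step 4
Reactants: 6 5-methoxy-2,2-dimethyl-3,4-dihydro-2H-chromene-6-carbaldehyde; 7 2,4-dihydroxy-6-methoxybenzaldehyde
Product: 11 7-hydroxy-5-methoxy-3-(5-methoxy-2,2-dimethyl-3,4-dihydro-2H-chromen-6-yl)-2H-chromen-2-one (target), via vinylformamide 8 (not isolated), via N-formylketenimine 9 (not isolated), via 2-iminochromene 10 (not isolated)
Conditions: TosMIC (1.1 equiv), tBuOK (2.3 equiv), THF, −50 °C, 1 h; then 7 (1.1 equiv) + tBuOK (2.2 equiv) in DMF, −50 → 65 °C, 4 h; then 2 M aq. HCl, 50 °C, 1 h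
Reagents that add atoms: p-toluenesulfonylmethyl isocyanide (TosMIC) [C-]#[N+]CS(=O)(=O)c1ccc(C)cc1; water O
Why: Proposed new method: an interrupted van Leusen reductive cyanation in which the N-formylketenimine 9, released from the potassium salt of 8 by loss of sulfinate, is captured at its central carbon by the ortho-aryloxide of 7 (new C2–O1 bond) instead of being deformylated by methanol; the aza-enolate so formed sits next to the formyl group and closes by intramolecular aldol addition, N-to-O formyl transfer and loss of formate give 10, and mild acid hydrolysis of the C=N bond gives the lactone; capture at the 4-aryloxide or early deformylation only gives an aryl imidate or the arylacetonitrile anion, both of which feed the same 2-iminochromene by Knoevenagel addition and Pinner-type O-attack on the nitrile; the closest known reactions are the van Leusen aldehyde-to-nitrile homologation, the salicylaldehyde–arylacetonitrile iminocoumarin condensation and the capture of N-sulfonylketenimines by salicylaldehydes; no stereocentre is formed.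

**Compound list**
1 | 2,4-dihydroxybenzaldehyde | O=Cc1ccc(O)cc1O | starting material
2 | 3-methylbut-2-enal | CC(C)=CC=O | starting material
3 | (3Z)-2-hydroxy-3-(3-methylbut-2-en-1-ylidene)-4-oxocyclohexa-1,5-diene-1-carbaldehyde (not isolated) | CC(C)=C/C=C1\C(=O)C=CC(C=O)=C1O | intermediate
4 | 5-hydroxy-2,2-dimethyl-2H-chromene-6-carbaldehyde | CC1(C)C=Cc2c(O1)ccc(C=O)c2O | intermediate
5 | 5-hydroxy-2,2-dimethyl-3,4-dihydro-2H-chromene-6-carbaldehyde | CC1(C)CCc2c(O1)ccc(C=O)c2O | intermediate
6 | 5-methoxy-2,2-dimethyl-3,4-dihydro-2H-chromene-6-carbaldehyde | COc1c(C=O)ccc2OC(C)(C)CCc12 | intermediate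
7 | 2,4-dihydroxy-6-methoxybenzaldehyde | COc1cc(O)cc(O)c1C=O | starting material
8 | N-[2-(5-methoxy-2,2-dimethyl-3,4-dihydro-2H-chromen-6-yl)-1-(4-methylphenyl)sulfonylethenyl]formamide (present as potassium salt, not isolated; double-bond geometry not controlled and without consequence, so not written) | O=CNC(=Cc1ccc2OC(C)(C)CCc2c1OC)S(=O)(=O)c1ccc(C)cc1 | intermediate
9 | N-[2-(5-methoxy-2,2-dimethyl-3,4-dihydro-2H-chromen-6-yl)ethenylidene]formamide (not isolated) | O=CN=C=Cc1ccc2OC(C)(C)CCc2c1OC | intermediate
10 | 2-imino-5-methoxy-3-(5-methoxy-2,2-dimethyl-3,4-dihydro-2H-chromen-6-yl)-2H-chromen-7-ol (not isolated) | N=C1Oc2cc(O)cc(OC)c2C=C1c1ccc2OC(C)(C)CCc2c1OC | intermediate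
11 | 7-hydroxy-5-methoxy-3-(5-methoxy-2,2-dimethyl-3,4-dihydro-2H-chromen-6-yl)-2H-chromen-2-one | COc1c(-c2cc3c(OC)cc(O)cc3oc2=O)ccc2c1CCC(C)(C)O2 | target

**Step count**
Total steps: 4. Longest linear sequence: 4 (1 → 4 → 5 → 6 → 11).

**Steps most likely to fail, with fallbacks**

Step 4 (the new three-component lactone closure). The ketenimine may be deformylated before it is captured, the dianion of 7 may react sluggishly, or the 4-aryloxide may divert material. The fallback uses only known chemistry and sets out from 6. Classical reductive cyanation (TosMIC, tBuOK, DME, −50 °C, then MeOH, reflux) gives 2-(5-methoxy-2,2-dimethyl-3,4-dihydro-2H-chromen-6-yl)acetonitrile F1, which is isolated. Amine-catalysed Knoevenagel–Pinner condensation of F1 with 7 (piperidine, EtOH, reflux) comes back to the route at 10, which is hydrolysed to 11 with aqueous HCl as in step 4.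

Step 1 (chromenylation). The enal can oligomerise and the yield can be moderate. The fallback sets out from 1 and replaces the aldol/electrocyclisation by O-alkylation and a propargyl Claisen sequence. Selective alkylation of the non-chelated 4-OH with 3-chloro-3-methylbut-1-yne (K2CO3, KI, acetone, reflux) gives 2-hydroxy-4-[(2-methylbut-3-yn-2-yl)oxy]benzaldehyde F2. Heating F2 in N,N-diethylaniline at 190 °C (propargyl Claisen shift to C3, 1,5-hydrogen shift, oxa-6π closure) comes back to the route at 4.

Step 2 (hydrogenation). The aldehyde may be over-reduced to the benzylic alcohol or the methyl compound. The fallback sets out from 4 and swaps metal-catalysed H2 addition for metal-free diimide transfer reduction (2-nitrobenzenesulfonohydrazide, Et3N, CH2Cl2, rt), which reduces only the nonpolar C=C bond and cannot touch C=O. It comes back to the route at 5 and makes no new compound (F0).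

**Further compounds**
F1 | step 4 | 2-(5-methoxy-2,2-dimethyl-3,4-dihydro-2H-chromen-6-yl)acetonitrile | N#CCc1ccc2OC(C)(C)CCc2c1OC
F2 | step 1 | 2-hydroxy-4-[(2-methylbut-3-yn-2-yl)oxy]benzaldehyde | C#CC(C)(C)Oc1ccc(C=O)c(O)c1
F0 | step 2 | none | none
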